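1. The amounts first: in every flask the protic impurity equals the electrophile charge, and the nucleophile charge differs.

the same everywhere: electrophile 20 mM

| charge | nucleophile | protic impurity | remark | time |
|---|---|---|---|---|
| Friday's | 0.78 equiv | 20 mM | run made earlier |  |
| Monday's | 1.5 equiv | 20 mM | run made earlier |  |
| winter | 2.40 equiv | 20.0 mM |  | 15 min |
| autumn | 1.20 equiv | 20.0 mM |  | 15 min |

- Friday's (time / min: electrophile / %, product / %): 4.00: 85.5, 14.5; 8.00: 82.1, 15.0; 12.0: 82.2, 17.3; 15.0: 82.9, 18.0
- Monday's (time / min: electrophile / %, product / %): 2.00: 81.7, 19.9; 5.00: 71.6, 30.2; 10.0: 64.9, 34.7; 15.0: 63.3, 37.2

(scatter of a reading: 1 percentage point)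

- the numbers in the tables scatter with a standard deviation of 1 percentage point

- part of the electrophile that has reacted at the end, winter
- part of the electrophile that has reacted at the end, autumn
- what raising the equivalents of nucleophile from its lowest to its highest value here does to the part of the electrophile that has reacted (changes below 5 percentage points count as none) (no change / it rises / it falls)

2. At 15.0 min, Friday's flask holds 18.0 % product from 0.78 equiv of nucleophile, and Monday's holds 37.2 % from 1.5 equiv. Per equivalent these are 0.231 and 0.248, equal within the scatter. Their mean is 0.239: the product yield per equivalent, the fraction of the electrophile charge turned into product per equivalent of nucleophile charged.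

3. Low extreme: electrophile and impurity stay near their charges, so the ratio of their rates stays constant and the nucleophile splits in a fixed share. Product is then this yield times the equivalents: 28.7 % for autumn and 57.5 % for winter.

4. High extreme: the nucleophile stays at its charge, and the electrophile decays exponentially, a pseudo-first-order loss with a constant proportional to the nucleophile charge. Monday's first reading gives 0.101 min⁻¹, which scales to 91.2 % reacted in winter. For Monday's flask the same reckoning gives 78.0 % at 15.0 min, against 37.2 % product read, so that flask stands on the low line.

5. In winter, the low line leaves 1.83 equiv of nucleophile outside product, more than the 1.00 equiv of impurity can consume one for one. The reckoning therefore puts winter above 57.5 % and below the high line, autumn on its low line, and conversion rising with the charge.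

6. The forecast gives 63 % (53 % to 80 %) for winter, 30 % (26 % to 34 %) for autumn, and for the trend it rises, on the ground that “conversion tracks nucleophile charged”.

    electrophile + nucleophile → acid set free + product (k = 5.20 L mol⁻¹ min⁻¹)
    nucleophile + acid set free ⇌ protonated nucleophile, settled at all times (K = 85000 L mol⁻¹)
    nucleophile + protic impurity → quenched reagent (k = 15.0 L mol⁻¹ min⁻¹)

The flask gives 62.9 % in winter and 28.6 % in autumn, and for the trend it rises, by 34 points. At the end of autumn, 1.41 % of the charged nucleophile is still free. The yield per equivalent comes to 0.238 in autumn and 0.262 in winter, beside the 0.239 read from the earlier runs. For a neighbour of autumn charged with 0.300 equiv of nucleophile, 0.239 per equivalent gives 7.17 %, and that flask reaches 6.56 %.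

The earlier runs and the new flask are simulated on assumed constants, noise included.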